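## Structural features

The target is a linear C15 chain (C1 = alkyne CH, C15 = ethyl CH3) folded into a single ring, an oxocane whose oxygen joins C6 and C12. The ring carries a (Z)-pent-2-en-4-ynyl chain at C6 (C1–C5) and a 1-bromopropyl group at C12 (C13–C15), trans to each other across the ether oxygen. Read from the SMILES string, the configuration is (3Z,6S,7S,9S,10S,12R,13R). Three pairs of stereocentres are adjacent: C6/C7 (side chain and chlorine cis), C9/C10 (chlorine and acetoxy trans) and C12/C13 (ring carbon and exocyclic bromide). The C7 and C9 chlorides face each other across the C8 methylene and are trans. The fragile groups are the terminal Z-enyne (radicals, ozone, base), the C10 acetate (hydride, base), and the secondary bromide and chlorides β to oxygen (elimination, participation by the ring oxygen). The real difficulty is closing a medium ring while placing five ring stereocentres, two of them C–Cl bonds. The key step exploits the unit O–C6–C7(Cl)–C8H2–C9(Cl): it is a trichloroacetate (O–C(=O)–CCl3) added across a terminal C8=C9 alkene, with C7–C8 as the ring-closing bond of the eight-membered ring.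

## Logic of the disconnections

**25 from 24.** The C13–Br bond is cut. The bromide is the most elimination-prone group and is therefore installed last; C13 can then travel as an oxygenated centre taken from 1. The forward step must be an SN2 bromination with clean inversion (13S to 13R) on a hindered carbinol, leaving enyne, acetate and chlorides alone.

**24 from 22 (through 23), and 22 from 19 + 20.** The two silyl groups and then the C3=C4 bond are cut. The enyne would not survive ozone, radicals or strong Lewis acids, so it follows steps 8–12; the side chain shrinks to a two-carbon aldehyde. The olefination must be Z-selective and fast at low temperature, sparing the acetate and not enolising the β-alkoxy aldehyde.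

**19 from 17, and 17 from 16.** C4=O is traced to a terminal alkene and the C7–H bond back to C7–Cl. Setting C7 after C6 lets the C6 substituent steer hydrogen delivery, and C7 becomes the non-stereogenic CCl2 group that the ring closure supplies. The reduction must stop at the monochloride, be face-selective, and leave the alkene and the C9 chloride untouched.

**16 from 14 + 15, and 14 from 12.** The C5–C6 bond is cut and C6 is returned to the carboxyl level. This removes C3–C5 and leaves a lactone. The hydride must distinguish the lactone from the C10 acetate, the acetal must ionise next to CCl2, and the allyl group must enter trans to the C12 substituent.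

**12 from 11.** The C7–C8 and C9–Cl bonds are cut. This opens the only ring and removes the C9 stereocentre, leaving an acyclic ester. The forward step needs 8-endo regiochemistry, chlorine delivery anti to the C10 acetoxy group, and dilution.

**11 from 9 + 10, and 9 from 8.** The two acyl C–O bonds are cut, so both esters derive from one syn-1,3-diol. The C10 acetate is the target's own group, shields one face in step 8, and keeps a free C10 hydroxyl from attacking the activated lactone across the ring later. The two secondary hydroxyls must be told apart; enzyme shape selectivity does this at O10, and a forcing acylation follows at O12.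

**8 from 6, and 6 from 4 + 5.** The C10–H and C11–C12 bonds are cut (directed reduction, then aldol). C8–C11 come from 5 and C12–C15 from 4. The aldol needs Felkin control at C12, and the reduction must be 1,3-syn and 1,2-selective on a vinyl ketone.

**4 from 3, 2 and 1.** Only functional-group changes remain; C13 comes from the chiral pool. The α-silyloxy aldehyde must not epimerise.

## Other disconnections considered

**Alternative 1:** The eight ring atoms are stored as a cyclopentene (C6–C10) fused to a dihydrofuran in the bicyclic enol ether A1. O3 cleavage of its tetrasubstituted C6=C10 bond would release the keto-lactone A2.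
- In favour: the medium ring is unveiled rather than closed, so there is no entropic penalty and no dilution. On predictability of ring formation this alternative is the better one.
- In favour: C7 and C9 would later become chlorides by SN2 inversion of defined alcohols, which is more secure than radical face selectivity. On stereochemical certainty at C7 and C9 it is also the better one.
- Against: A2 carries oxygen, not chlorine, at C7 and C9. Two deoxychlorinations on an eight-membered ring are needed, one beside the C10 carbonyl where β-elimination and epimerisation threaten.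
- Against: three different hydroxyl protecting groups must be shed in order, and C10 must be reduced from the right face and acetylated.
- Equal: C6 must still be taken from lactone to C-substituted ether as in the chosen plan, and probably more easily, since no CCl2 group retards ionisation.
- Step economy: the chosen plan is clearly shorter, because both chlorines arrive with C6 and C7 in one reagent.

**Alternative 2:** The C7–C9 bond of a cyclopropane is the cut, tracing the oxocane to the oxepane-fused trimethylsilyloxy cyclopropane A3. FeCl3 (trivalent iron) would oxidise the silyloxy cyclopropane, cleave the ring-fusion bond to a C7 ketone and a C9 radical, and transfer chlorine to give A4.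
- In favour: a seven-membered ether is easier to close than an eight-membered one, and strain drives the enlargement.
- In favour: A4 already holds the allyl group and the C13 bromide, so the endgame at C1–C5 and C13 is shorter than in the chosen plan (better on that count).
- Equal: C9–Cl forms in the same event as the skeletal change, and the C9 radical meets the same face-selectivity question as in the chosen plan.
- Against: C7 emerges as a ketone and needs a face-selective reduction and an inversion chlorination between C6 and C8.
- Against: A4 is a β-chloro ketone that can lose HCl to an enone, C6 becomes epimerisable, and the C9 radical could also add to the allyl double bond.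
- Against: FeCl3 is a Lewis acid toward the silyl ether and the secondary bromide, and the silyl ether must still be exchanged for acetate.
- Step economy: no net gain once the four stereocentres of A3 are counted.

**Alternative 3:** The O–C6 and C5–C6 bonds are the cuts. Cu(CF3COCHCOCF3)2 would decompose the acyclic diazoketone A5; the C12 allyl ether oxygen would add to the copper carbenoid, and a [2,3]-shift of the allyl group in the eight-membered oxonium ylide would give A6.
- In favour: one step closes the ring, makes C5–C6, sets C6 against C12 and delivers the allyl group. It needs no lactone-to-ether conversion and no ionisation beside CCl2, so at C6 it is the better plan.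
- Equal: the acetate and the C9 chloride are already in place.
- Against: eight is the least favourable ring size for ylide formation; C–H insertion and carbene dimerisation would compete.
- Against: in A5 the C9 chloride is β to the C7 carbonyl, so HCl loss threatens during diazoketone formation with CH2N2 and afterwards.
- Against: the chain must have C9, C10, C12 and C13 set one by one in acyclic form, and C7 again ends as a ketone needing two more stereo-defining steps.
- Comparison: the chosen radical closure operates on its best-precedented ring size and brings the C7 chlorine with it. Overall step count is about equal.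

Key step: step 8

Assumption: the SMILES string is taken as the absolute configuration, (3Z,6S,7S,9S,10S,12R,13R) in chain numbering.
Ring compounds are named with oxocane locants O1, C2 (chain C6), C3 (C7), C4 (C8), C5 (C9), C6 (C10), C7 (C11), C8 (C12).

## Route

Step 1
Reactants: 1 (2S)-2-hydroxybutanoic acid
Product: 2 methyl (2S)-2-hydroxybutanoate
Conditions: MeOH, H2SO4 (cat.), reflux
Reagents that add atoms: methanol, CO
Why: Fischer esterification; the stereocentre is not involved and α-hydroxy acids esterify without racemisation under these conditions.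

Step 2
Reactants: 2 methyl (2S)-2-hydroxybutanoate
Product: 3 methyl (2S)-2-[(tert-butyldimethylsilyl)oxy]butanoate
Conditions: TBSCl, imidazole, DMF, 0 °C to rt
Reagents that add atoms: tert-butyldimethylsilyl chloride, CC(C)(C)[Si](C)(C)Cl
Why: Imidazole-promoted silylation of a secondary alcohol; the silyl ether does not chelate, as step 4 requires, and is kept until step 14.

Step 3
Reactants: 3 methyl (2S)-2-[(tert-butyldimethylsilyl)oxy]butanoate
Product: 4 (2S)-2-[(tert-butyldimethylsilyl)oxy]butanal
Conditions: i-Bu2AlH (1.05 equiv), CH2Cl2, –78 °C; aq. KNaC4H4O6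
Reagents that add atoms: none
Why: Partial ester reduction through a tetrahedral aluminium hemiacetal that collapses only on work-up; the aldehyde should be used at once so that C13 does not epimerise.

Step 4
Reactants: 4 (2S)-2-[(tert-butyldimethylsilyl)oxy]butanal; 5 2-(trimethylsilyloxy)buta-1,3-diene
Product: 6 (5R,6S)-6-[(tert-butyldimethylsilyl)oxy]-5-hydroxyoct-1-en-3-one
Conditions: BF3·OEt2 (1.1 equiv), CH2Cl2, –78 °C; aq. NaHCO3
Reagents that add atoms: none
Why: Mukaiyama aldol addition; BF3 binds only the aldehyde oxygen, so the enol silane should attack in the polar Felkin–Anh sense, anti to the C13–O bond, giving the 12,13-anti adduct (C12 R). The hydroxy vinyl ketone is kept cold and carried on directly because it can close to a tetrahydropyranone by oxa-Michael addition.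

Step 5
Reactants: 6 (5R,6S)-6-[(tert-butyldimethylsilyl)oxy]-5-hydroxyoct-1-en-3-one
Product: 8 (3S,5R,6S)-6-[(tert-butyldimethylsilyl)oxy]oct-1-ene-3,5-diol, via Et2B aldolate 7 (not isolated)
Conditions: Et2BOMe, THF/MeOH 4:1, –78 °C; NaBH4, –78 °C; then MeOH, rt, evaporation from MeOH
Reagents that add atoms: none
Why: Narasaka–Prasad 1,3-syn reduction; the boron chelate fixes a half-chair to which external hydride adds axially, giving the 10,12-syn diol (C10 S). Chelate activation of the carbonyl should favour 1,2- over 1,4-hydride addition.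

Step 6
Reactants: 8 (3S,5R,6S)-6-[(tert-butyldimethylsilyl)oxy]oct-1-ene-3,5-diol
Product: 9 (3S,5R,6S)-6-[(tert-butyldimethylsilyl)oxy]-5-hydroxyoct-1-en-3-yl acetate
Conditions: Novozym 435 (immobilised Candida antarctica lipase B), vinyl acetate, t-BuOMe, 30 °C
Reagents that add atoms: vinyl acetate, CC(=O)OC=C
Why: Lipase-catalysed irreversible transesterification; the C10 carbinol has one small (vinyl) and one large flank in the arrangement this lipase acylates fast, whereas the C12 carbinol has two large flanks, so only O10 should be acetylated. Any 10-epi diol from step 5 has the slow-reacting arrangement and should stay behind.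

Step 7
Reactants: 9 (3S,5R,6S)-6-[(tert-butyldimethylsilyl)oxy]-5-hydroxyoct-1-en-3-yl acetate; 10 trichloroacetyl chloride
Product: 11 (3S,5R,6S)-3-(acetyloxy)-6-[(tert-butyldimethylsilyl)oxy]oct-1-en-5-yl trichloroacetate
Conditions: pyridine, CH2Cl2, 0 °C
Reagents that add atoms: none
Why: Pyridine-catalysed acylation with a very reactive acid chloride esterifies the hindered C12 hydroxyl at 0 °C, fast enough to outrun acetyl migration.

Step 8
Reactants: 11 (3S,5R,6S)-3-(acetyloxy)-6-[(tert-butyldimethylsilyl)oxy]oct-1-en-5-yl trichloroacetate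
Product: 12 (5S,6S,8R)-8-[(1S)-1-[(tert-butyldimethylsilyl)oxy]propyl]-3,3,5-trichloro-2-oxooxocan-6-yl acetate
Conditions: CuCl (30 mol %), 2,2'-bipyridine (30 mol %), ClCH2CH2Cl (0.02 M, degassed), 80 °C
Reagents that add atoms: none
Why: Kharasch-type atom-transfer radical cyclisation: CuCl(bipy) (monovalent copper) reversibly abstracts one chlorine from the CCl3 group, giving the electrophilic C7 dichloro(alkoxycarbonyl)methyl radical and CuCl2(bipy) (divalent copper). The radical adds to the terminal C8 of the C8=C9 alkene (C7–C8 bond) in an 8-endo-trig closure, the only ring formed; 7-exo attack at the substituted C9 would give a primary radical and is not reached comfortably from the preferred Z (s-trans) ester geometry, which an eight-membered transition state can keep. The secondary C9 radical then takes chlorine back from CuCl2(bipy), regenerating CuCl(bipy), so the process is redox-neutral and catalytic. The closest known reaction type is the copper- or ruthenium-catalysed 8-endo chlorine-transfer cyclisation of pent-4-enyl trichloroacetates to 3,3,5-trichlorooxocan-2-ones, of which 11 is a substituted member. The new stereocentre C9 is set in the chlorine-transfer step: the bulky CuCl2(bipy) donor should approach the ring radical on the face opposite the adjacent C10 acetoxy group, giving the 9,10-trans (9S) chloride. Chemoselectivity rests on bond strengths: the secondary chloride and the α,α-dichloro ester of the product are not re-activated at a useful rate, and chlorine transfer should be much faster than a 1,2-acyloxy shift of the β-acetoxy radical. High dilution suppresses intermolecular addition.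

Step 9
Reactants: 12 (5S,6S,8R)-8-[(1S)-1-[(tert-butyldimethylsilyl)oxy]propyl]-3,3,5-trichloro-2-oxooxocan-6-yl acetate
Product: 14 (5S,6S,8R)-8-[(1S)-1-[(tert-butyldimethylsilyl)oxy]propyl]-3,3,5-trichlorooxocane-2,6-diyl diacetate (both C2 epimers), via i-Bu2Al lactolate 13 (not isolated)
Conditions: i-Bu2AlH (1.1 equiv), CH2Cl2, –78 °C; then pyridine, DMAP, Ac2O, –78 to 0 °C
Reagents that add atoms: acetic anhydride, CC(=O)OC(C)=O
Why: Reductive acetylation of a lactone (hydride addition, then O-acetylation of the aluminium lactolate in the same flask). The two α-chlorines make the lactone carbonyl far more electrophilic than the C10 acetate and stabilise the tetrahedral intermediate, so one equivalent of hydride at –78 °C should be chemoselective and the ring should not open before trapping.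

Step 10
Reactants: 14 (5S,6S,8R)-8-[(1S)-1-[(tert-butyldimethylsilyl)oxy]propyl]-3,3,5-trichlorooxocane-2,6-diyl diacetate; 15 allyltrimethylsilane
Product: 16 (2S,5S,6S,8R)-2-allyl-8-[(1S)-1-[(tert-butyldimethylsilyl)oxy]propyl]-3,3,5-trichlorooxocan-6-yl acetate
Conditions: TMSOTf (1.5 equiv), CH2Cl2, –40 to 0 °C
Reagents that add atoms: none
Why: Hosomi–Sakurai-type C-allylation of the cyclic oxocarbenium ion released from the lactol acetate; the strong silyl Lewis acid is chosen because the CCl2 group retards ionisation, which one aligned C–Cl bond can partly offset by hyperconjugation. The allylsilane should add to the face of the eight-membered cation opposite the C12 side chain, giving the 2,8-trans ether (C6 S); with C7 still CCl2 there is no adjacent stereocentre to oppose this.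

Step 11
Reactants: 16 (2S,5S,6S,8R)-2-allyl-8-[(1S)-1-[(tert-butyldimethylsilyl)oxy]propyl]-3,3,5-trichlorooxocan-6-yl acetate
Product: 17 (2S,3S,5S,6S,8R)-2-allyl-8-[(1S)-1-[(tert-butyldimethylsilyl)oxy]propyl]-3,5-dichlorooxocan-6-yl acetate
Conditions: (Me3Si)3SiH (1.1 equiv, slow addition), Et3B/air (cat.), toluene, 0 °C
Reagents that add atoms: none
Why: Radical-chain mono-dechlorination of a geminal dichloride; the geminal C–Cl bonds are weaker than the isolated C9–Cl bond, so one equivalent of silane should stop at the monochloride. The bulky silane should deliver hydrogen to the C7 radical anti to the adjacent C6 allyl group, leaving chlorine cis to it (C7 S); low silane concentration lets any silyl-radical adduct of the alkene revert.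

Step 12
Reactants: 17 (2S,3S,5S,6S,8R)-2-allyl-8-[(1S)-1-[(tert-butyldimethylsilyl)oxy]propyl]-3,5-dichlorooxocan-6-yl acetate
Product: 19 (2S,3S,5S,6S,8R)-8-[(1S)-1-[(tert-butyldimethylsilyl)oxy]propyl]-3,5-dichloro-2-(2-oxoethyl)oxocan-6-yl acetate, via ozonide 18 (not isolated)
Conditions: O3, CH2Cl2, –78 °C; then PPh3, –78 °C to rt
Reagents that add atoms: ozone, [O-][O+]=O
Why: Ozonolysis with reductive work-up (Criegee mechanism); the terminal alkene is the only ozone-reactive group.

Step 13
Reactants: 19 (2S,3S,5S,6S,8R)-8-[(1S)-1-[(tert-butyldimethylsilyl)oxy]propyl]-3,5-dichloro-2-(2-oxoethyl)oxocan-6-yl acetate; 20 1,3-bis(triisopropylsilyl)propyne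
Product: 22 (2S,3S,5S,6S,8R)-8-[(1S)-1-[(tert-butyldimethylsilyl)oxy]propyl]-3,5-dichloro-2-[(2Z)-5-(triisopropylsilyl)pent-2-en-4-yn-1-yl]oxocan-6-yl acetate, via Li beta-silylalkoxide 21 (not isolated)
Conditions: 20, n-BuLi, THF, –78 °C; then 19, –78 to 0 °C; aq. NH4Cl
Reagents that add atoms: none
Why: Peterson olefination; the bulky silyl groups favour the β-silyl alkoxide whose syn-elimination gives the Z-enyne. Addition to the aldehyde at –78 °C should outpace attack on the acetate and enolisation.

Step 14
Reactants: 22 (2S,3S,5S,6S,8R)-8-[(1S)-1-[(tert-butyldimethylsilyl)oxy]propyl]-3,5-dichloro-2-[(2Z)-5-(triisopropylsilyl)pent-2-en-4-yn-1-yl]oxocan-6-yl acetate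
Product: 24 (2S,3S,5S,6S,8R)-3,5-dichloro-8-[(1S)-1-hydroxypropyl]-2-[(2Z)-pent-2-en-4-yn-1-yl]oxocan-6-yl acetate, via C-desilylated enyne 23 (not isolated)
Conditions: Bu4NF (3 equiv), AcOH (3 equiv), THF, 0 °C to rt
Reagents that add atoms: none
Why: Fluoride-mediated desilylation, alkynyl C–Si first and then the secondary O–Si bond; acetic acid buffering keeps the medium non-basic so that the acetate and the β-chloro ether are not attacked.

Step 15
Reactants: 24 (2S,3S,5S,6S,8R)-3,5-dichloro-8-[(1S)-1-hydroxypropyl]-2-[(2Z)-pent-2-en-4-yn-1-yl]oxocan-6-yl acetate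
Product: 25 (2S,3S,5S,6S,8R)-8-[(1R)-1-bromopropyl]-3,5-dichloro-2-[(2Z)-pent-2-en-4-yn-1-yl]oxocan-6-yl acetate
Conditions: CBr4, P(n-C8H17)3, toluene, 70 °C
Reagents that add atoms: carbon tetrabromide, BrC(Br)(Br)Br
Why: Appel-type bromination; bromide displaces the alkoxyphosphonium group in an SN2 step, inverting C13 from S to R. The lipophilic phosphine in hot toluene suits hindered carbinols next to an ether oxygen.

## Compound list

1 | (2S)-2-hydroxybutanoic acid | CC[C@H](O)C(=O)O | starting material
2 | methyl (2S)-2-hydroxybutanoate | CC[C@H](O)C(=O)OC | intermediate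
3 | methyl (2S)-2-[(tert-butyldimethylsilyl)oxy]butanoate | CC[C@H](O[Si](C)(C)C(C)(C)C)C(=O)OC | intermediate
4 | (2S)-2-[(tert-butyldimethylsilyl)oxy]butanal | CC[C@H](O[Si](C)(C)C(C)(C)C)C=O | intermediate
5 | 2-(trimethylsilyloxy)buta-1,3-diene | C=CC(=C)O[Si](C)(C)C | starting material
6 | (5R,6S)-6-[(tert-butyldimethylsilyl)oxy]-5-hydroxyoct-1-en-3-one | C=CC(=O)C[C@@H](O)[C@@H](O[Si](C)(C)C(C)(C)C)CC | intermediate
7 | (5R,6S)-6-[(tert-butyldimethylsilyl)oxy]-5-[(diethylboranyl)oxy]oct-1-en-3-one (boron chelate, not isolated) | C=CC(=O)C[C@@H](OB(CC)CC)[C@@H](O[Si](C)(C)C(C)(C)C)CC | intermediate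
8 | (3S,5R,6S)-6-[(tert-butyldimethylsilyl)oxy]oct-1-ene-3,5-diol | C=C[C@@H](O)C[C@@H](O)[C@@H](O[Si](C)(C)C(C)(C)C)CC | intermediate
9 | (3S,5R,6S)-6-[(tert-butyldimethylsilyl)oxy]-5-hydroxyoct-1-en-3-yl acetate | C=C[C@@H](OC(C)=O)C[C@@H](O)[C@@H](O[Si](C)(C)C(C)(C)C)CC | intermediate
10 | trichloroacetyl chloride | ClC(=O)C(Cl)(Cl)Cl | starting material
11 | (3S,5R,6S)-3-(acetyloxy)-6-[(tert-butyldimethylsilyl)oxy]oct-1-en-5-yl trichloroacetate | C=C[C@@H](OC(C)=O)C[C@@H](OC(=O)C(Cl)(Cl)Cl)[C@@H](O[Si](C)(C)C(C)(C)C)CC | intermediate
12 | (5S,6S,8R)-8-[(1S)-1-[(tert-butyldimethylsilyl)oxy]propyl]-3,3,5-trichloro-2-oxooxocan-6-yl acetate | O=C1O[C@@H]([C@@H](O[Si](C)(C)C(C)(C)C)CC)C[C@H](OC(C)=O)[C@@H](Cl)CC1(Cl)Cl | intermediate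
13 | diisobutylaluminium lactolate of 12 (O2–Al(i-Bu)2, C2 epimers, not isolated) | CC(C)C[Al](CC(C)C)OC1O[C@@H]([C@@H](O[Si](C)(C)C(C)(C)C)CC)C[C@H](OC(C)=O)[C@@H](Cl)CC1(Cl)Cl | intermediate
14 | (5S,6S,8R)-8-[(1S)-1-[(tert-butyldimethylsilyl)oxy]propyl]-3,3,5-trichlorooxocane-2,6-diyl diacetate (C2 epimers) | CC(=O)OC1O[C@@H]([C@@H](O[Si](C)(C)C(C)(C)C)CC)C[C@H](OC(C)=O)[C@@H](Cl)CC1(Cl)Cl | intermediate
15 | allyltrimethylsilane | C=CC[Si](C)(C)C | starting material
16 | (2S,5S,6S,8R)-2-allyl-8-[(1S)-1-[(tert-butyldimethylsilyl)oxy]propyl]-3,3,5-trichlorooxocan-6-yl acetate | C=CC[C@@H]1O[C@@H]([C@@H](O[Si](C)(C)C(C)(C)C)CC)C[C@H](OC(C)=O)[C@@H](Cl)CC1(Cl)Cl | intermediate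
17 | (2S,3S,5S,6S,8R)-2-allyl-8-[(1S)-1-[(tert-butyldimethylsilyl)oxy]propyl]-3,5-dichlorooxocan-6-yl acetate | C=CC[C@@H]1O[C@@H]([C@@H](O[Si](C)(C)C(C)(C)C)CC)C[C@H](OC(C)=O)[C@@H](Cl)C[C@@H]1Cl | intermediate
18 | 1,2,4-trioxolane (ozonide) of 17, ring stereocentres as in 17, trioxolane carbon unassigned (not isolated) | C1OC(OO1)C[C@@H]2O[C@@H]([C@@H](O[Si](C)(C)C(C)(C)C)CC)C[C@H](OC(C)=O)[C@@H](Cl)C[C@@H]2Cl | intermediate
19 | (2S,3S,5S,6S,8R)-8-[(1S)-1-[(tert-butyldimethylsilyl)oxy]propyl]-3,5-dichloro-2-(2-oxoethyl)oxocan-6-yl acetate | O=CC[C@@H]1O[C@@H]([C@@H](O[Si](C)(C)C(C)(C)C)CC)C[C@H](OC(C)=O)[C@@H](Cl)C[C@@H]1Cl | intermediate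
20 | 1,3-bis(triisopropylsilyl)propyne | CC(C)[Si](C(C)C)(C(C)C)CC#C[Si](C(C)C)(C(C)C)C(C)C | starting material
21 | lithium β-silyl alkoxide from 19 and lithiated 20 (the diastereomer that gives the Z-alkene by syn-elimination; carbinol and silyl-bearing carbons unassigned, not isolated) | [Li]OC(C[C@@H]1O[C@@H]([C@@H](O[Si](C)(C)C(C)(C)C)CC)C[C@H](OC(C)=O)[C@@H](Cl)C[C@@H]1Cl)C(C#C[Si](C(C)C)(C(C)C)C(C)C)[Si](C(C)C)(C(C)C)C(C)C | intermediate
22 | (2S,3S,5S,6S,8R)-8-[(1S)-1-[(tert-butyldimethylsilyl)oxy]propyl]-3,5-dichloro-2-[(2Z)-5-(triisopropylsilyl)pent-2-en-4-yn-1-yl]oxocan-6-yl acetate | CC(C)[Si](C(C)C)(C(C)C)C#C/C=C\C[C@@H]1O[C@@H]([C@@H](O[Si](C)(C)C(C)(C)C)CC)C[C@H](OC(C)=O)[C@@H](Cl)C[C@@H]1Cl | intermediate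
23 | (2S,3S,5S,6S,8R)-8-[(1S)-1-[(tert-butyldimethylsilyl)oxy]propyl]-3,5-dichloro-2-[(2Z)-pent-2-en-4-yn-1-yl]oxocan-6-yl acetate (not isolated) | C#C/C=C\C[C@@H]1O[C@@H]([C@@H](O[Si](C)(C)C(C)(C)C)CC)C[C@H](OC(C)=O)[C@@H](Cl)C[C@@H]1Cl | intermediate
24 | (2S,3S,5S,6S,8R)-3,5-dichloro-8-[(1S)-1-hydroxypropyl]-2-[(2Z)-pent-2-en-4-yn-1-yl]oxocan-6-yl acetate | C#C/C=C\C[C@@H]1O[C@@H]([C@@H](O)CC)C[C@H](OC(C)=O)[C@@H](Cl)C[C@@H]1Cl | intermediate
25 | (2S,3S,5S,6S,8R)-8-[(1R)-1-bromopropyl]-3,5-dichloro-2-[(2Z)-pent-2-en-4-yn-1-yl]oxocan-6-yl acetate | C#C/C=C\C[C@@H]1O[C@@H]([C@H](Br)CC)C[C@H](OC(C)=O)[C@@H](Cl)C[C@@H]1Cl | target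

## Step count and least certain steps

Total: 15 steps. Longest linear sequence: 15 steps (1 to 25); compounds 5, 10, 15 and 20 are purchased.

**Step 8 (key step).** The most likely failure is insufficient facial discrimination when CuCl2(bipy) transfers chlorine to the C9 ring radical, because an acetoxy group is only a moderate shield on a flexible eight-membered ring. Intermolecular addition would intrude if dilution is relaxed. The fallback sets out from 8 and comes back at 12, replacing the shielding group with a larger one that is exchanged after ring closure. Selective silylation of the less hindered O10 (Et3SiCl, imidazole, CH2Cl2, –40 °C) would give (3S,5R,6S)-6-[(tert-butyldimethylsilyl)oxy]-3-[(triethylsilyl)oxy]oct-1-en-5-ol F1. Acylation with 10 and pyridine would give the trichloroacetate F2, and the same CuCl/2,2'-bipyridine cyclisation would give the C10 triethylsilyloxy lactone F3. Direct exchange of the triethylsilyl ether for acetate (Ac2O, Sc(OTf)3 cat., MeCN, –20 °C) would then deliver 12. This exchange never frees the C10 hydroxyl, which could otherwise attack the activated lactone across the ring.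

**Step 10.** The most likely failure is slow ionisation of the lactol acetate, because the adjacent CCl2 group destabilises the oxocarbenium ion; forcing the Lewis acid could then cost the silyl ether. The fallback sets out from 12 and comes back at 16, replacing acid-promoted addition of a π-nucleophile with displacement of an α-chloro ether by an organozinc reagent. i-Bu2AlH at –78 °C with aqueous work-up would give the lactol (5S,6S,8R)-8-[(1S)-1-[(tert-butyldimethylsilyl)oxy]propyl]-3,3,5-trichloro-2-hydroxyoxocan-6-yl acetate F4, which the two chlorines hold in the closed form. SOCl2 and pyridine in CH2Cl2 at 0 °C would give the α-chloro ether (5S,6S,8R)-8-[(1S)-1-[(tert-butyldimethylsilyl)oxy]propyl]-2,3,3,5-tetrachlorooxocan-6-yl acetate F5. CH2=CHCH2ZnBr in THF at –20 °C, a reagent that tolerates the acetate, would displace the activated chloride to give 16. The facial outcome would then have to be checked against the 2,8-trans requirement.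

**Step 11.** The most likely failure is loss of chemoselectivity: the silyl radical adds to the terminal alkene, or reduction runs on to the C7 methylene. Incomplete facial control of hydrogen transfer is the second risk. The fallback sets out from 16 and comes back at 19 by reversing the order of steps 11 and 12, so that no alkene is present in the radical step. Ozonolysis of 16 (O3, then PPh3) would give (2S,5S,6S,8R)-8-[(1S)-1-[(tert-butyldimethylsilyl)oxy]propyl]-3,3,5-trichloro-2-(2-oxoethyl)oxocan-6-yl acetate F6. Its mono-dechlorination with (Me3Si)3SiH and Et3B would give 19, with the larger oxoethyl group now directing hydrogen delivery.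

**Step 5.** The most likely failure is conjugate hydride addition or methoxide addition to the terminal vinyl ketone, or prior oxa-Michael closure of 6. The fallback sets out from 4 and comes back at 8, replacing the vinyl group with an alkyne that cannot suffer these reactions. Mukaiyama aldol addition of the trimethylsilyl enol ether of 4-(trimethylsilyl)but-3-yn-2-one to 4 (BF3·OEt2, –78 °C) would give (5R,6S)-6-[(tert-butyldimethylsilyl)oxy]-5-hydroxy-1-(trimethylsilyl)oct-1-yn-3-one F7. The same Et2BOMe/NaBH4 reduction would give (3S,5R,6S)-6-[(tert-butyldimethylsilyl)oxy]-1-(trimethylsilyl)oct-1-yne-3,5-diol F8. Bu4NF/AcOH at 0 °C would cleave only the alkynyl silane to give (3S,5R,6S)-6-[(tert-butyldimethylsilyl)oxy]oct-1-yne-3,5-diol F9. Semi-hydrogenation (H2, Pd/CaCO3 poisoned with Pb(OAc)2, quinoline) would then give 8.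

**Step 6.** The most likely failure is slow or no acyl transfer because the large silyloxy-bearing flank fits the enzyme poorly. The fallback sets out from 8 and comes back at 9 and makes no new compound (F0). It relies on steric rather than enzymatic discrimination: AcCl with 2,4,6-collidine in CH2Cl2 at –78 °C should acetylate the allylic O10 ahead of O12, which is shielded by the neighbouring silyl ether, and the regioisomer and diacetate would be removed by chromatography.

## Further compounds

F1 | step 8 | (3S,5R,6S)-6-[(tert-butyldimethylsilyl)oxy]-3-[(triethylsilyl)oxy]oct-1-en-5-ol | C=C[C@@H](O[Si](CC)(CC)CC)C[C@@H](O)[C@@H](O[Si](C)(C)C(C)(C)C)CC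
F2 | step 8 | (3S,5R,6S)-6-[(tert-butyldimethylsilyl)oxy]-3-[(triethylsilyl)oxy]oct-1-en-5-yl trichloroacetate | C=C[C@@H](O[Si](CC)(CC)CC)C[C@@H](OC(=O)C(Cl)(Cl)Cl)[C@@H](O[Si](C)(C)C(C)(C)C)CC
F3 | step 8 | (5S,6S,8R)-8-[(1S)-1-[(tert-butyldimethylsilyl)oxy]propyl]-3,3,5-trichloro-6-[(triethylsilyl)oxy]oxocan-2-one | O=C1O[C@@H]([C@@H](O[Si](C)(C)C(C)(C)C)CC)C[C@H](O[Si](CC)(CC)CC)[C@@H](Cl)CC1(Cl)Cl
F4 | step 10 | (5S,6S,8R)-8-[(1S)-1-[(tert-butyldimethylsilyl)oxy]propyl]-3,3,5-trichloro-2-hydroxyoxocan-6-yl acetate (C2 epimers) | OC1O[C@@H]([C@@H](O[Si](C)(C)C(C)(C)C)CC)C[C@H](OC(C)=O)[C@@H](Cl)CC1(Cl)Cl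
F5 | step 10 | (5S,6S,8R)-8-[(1S)-1-[(tert-butyldimethylsilyl)oxy]propyl]-2,3,3,5-tetrachlorooxocan-6-yl acetate (C2 epimers) | ClC1O[C@@H]([C@@H](O[Si](C)(C)C(C)(C)C)CC)C[C@H](OC(C)=O)[C@@H](Cl)CC1(Cl)Cl
F6 | step 11 | (2S,5S,6S,8R)-8-[(1S)-1-[(tert-butyldimethylsilyl)oxy]propyl]-3,3,5-trichloro-2-(2-oxoethyl)oxocan-6-yl acetate | O=CC[C@@H]1O[C@@H]([C@@H](O[Si](C)(C)C(C)(C)C)CC)C[C@H](OC(C)=O)[C@@H](Cl)CC1(Cl)Cl
F7 | step 5 | (5R,6S)-6-[(tert-butyldimethylsilyl)oxy]-5-hydroxy-1-(trimethylsilyl)oct-1-yn-3-one | C[Si](C)(C)C#CC(=O)C[C@@H](O)[C@@H](O[Si](C)(C)C(C)(C)C)CC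
F8 | step 5 | (3S,5R,6S)-6-[(tert-butyldimethylsilyl)oxy]-1-(trimethylsilyl)oct-1-yne-3,5-diol | C[Si](C)(C)C#C[C@@H](O)C[C@@H](O)[C@@H](O[Si](C)(C)C(C)(C)C)CC
F9 | step 5 | (3S,5R,6S)-6-[(tert-butyldimethylsilyl)oxy]oct-1-yne-3,5-diol | C#C[C@@H](O)C[C@@H](O)[C@@H](O[Si](C)(C)C(C)(C)C)CC
F0 | step 6 | none | none
A1 | alternative 1 | bicyclic enol ether: 8-[(tert-butyldimethylsilyl)oxy]-3-[1-[(tert-butyldiphenylsilyl)oxy]propyl]-6-[(4-methoxybenzyl)oxy]-2-oxabicyclo[3.3.0]oct-1(5)-ene (chain C7 silyl ether, C9 benzyl ether, C12 side chain) | O1[C@@H]([C@@H](O[Si](c2ccccc2)(c3ccccc3)C(C)(C)C)CC)CC4=C1[C@H](O[Si](C)(C)C(C)(C)C)C[C@H]4OCc5ccc(OC)cc5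
A2 | alternative 1 | keto-lactone: 3-[(tert-butyldimethylsilyl)oxy]-8-[1-[(tert-butyldiphenylsilyl)oxy]propyl]-5-[(4-methoxybenzyl)oxy]oxocane-2,6-dione | O=C1O[C@@H]([C@@H](O[Si](c2ccccc2)(c3ccccc3)C(C)(C)C)CC)CC(=O)[C@H](OCc4ccc(OC)cc4)C[C@H]1O[Si](C)(C)C(C)(C)C
A3 | alternative 2 | silyloxy cyclopropane: 2-allyl-4-(1-bromopropyl)-6-[(tert-butyldimethylsilyl)oxy]-1-(trimethylsilyloxy)-3-oxabicyclo[5.1.0]octane, cyclopropane methylene anti to the allyl and silyloxy groups | C=CC[C@@H]1O[C@@H]([C@H](Br)CC)C[C@H](O[Si](C)(C)C(C)(C)C)[C@H]2C[C@@]12O[Si](C)(C)C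
A4 | alternative 2 | 2,8-trans 2-allyl-8-(1-bromopropyl)-6-[(tert-butyldimethylsilyl)oxy]-5-chlorooxocan-3-one | C=CC[C@@H]1O[C@@H]([C@H](Br)CC)C[C@H](O[Si](C)(C)C(C)(C)C)[C@@H](Cl)CC1=O
A5 | alternative 3 | diazoketone: 7-(allyloxy)-8-[(tert-butyldimethylsilyl)oxy]-4-chloro-1-diazo-2-oxodecan-5-yl acetate | [N-]=[N+]=CC(=O)C[C@H](Cl)[C@@H](OC(C)=O)C[C@@H](OCC=C)[C@@H](O[Si](C)(C)C(C)(C)C)CC
A6 | alternative 3 | 2,8-trans 2-allyl-8-[1-[(tert-butyldimethylsilyl)oxy]propyl]-5-chloro-3-oxooxocan-6-yl acetate | C=CC[C@@H]1O[C@@H]([C@@H](O[Si](C)(C)C(C)(C)C)CC)C[C@H](OC(C)=O)[C@@H](Cl)CC1=O
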